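Numbering the chain from the ketone carbon C1 (on furan C3) to C13 (the exocyclic carbon on the tetronic acid ring), the route cuts C6–C7 and C9–C10. This frees C7–C8(=CH2)–C9, whose two methylene arms are equivalent and which lies between the furan/ketone half and the half bearing C12 and the lactone ring. Doubly metalated isobutene is alkylated in one flask, first with an (S)-configured primary iodide (C10–C13, silyl-protected), then with an E-allylic bromide (C1–C6, ketone as dioxolane). Both bonds and the exo-methylene arise together, with no ring closure. The tetronic acid ring is assembled last by olefination and Dieckmann condensation.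

Key step: step 11

Remark: the target is taken as drawn, with C12 of S configuration and the chain on the exocyclic alkene trans to the ring oxygen (5E). The chiral iodide is built by one-carbon extension of a C4 bromo alcohol, so that no step has to tell two primary hydroxyls apart or handle a 1,4-halo alcohol prone to tetrahydrofuran closure. The epoxide and carbinol centres made on the way are racemic and are destroyed before the fragments are joined.

Step 1
Reactants: 1 geranyl acetate
Product: 2 (E)-5-(3,3-dimethyloxiran-2-yl)-3-methylpent-2-en-1-yl acetate (6,7-epoxygeranyl acetate, racemic)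
Conditions: mCPBA (1.05 equiv), CH2Cl2, 0 °C
Reagents that add atoms: mCPBA, O=C(OO)c1cccc(Cl)c1
Why: Prilezhaev epoxidation is electrophilic, so the electron-rich distal alkene should react well ahead of the 2,3-alkene, which is deactivated by the allylic acetoxy group; the epoxide centre is uncontrolled and is destroyed in step 2.

Step 2
Reactants: 2 6,7-epoxygeranyl acetate
Product: 3 (E)-3-methyl-6-oxohex-2-en-1-yl acetate
Conditions: H5IO6 (1.1 equiv), THF–H2O, 0 °C
Reagents that add atoms: none
Why: Periodic acid hydrates the epoxide (water entering at the tertiary carbon, so the aldehyde keeps the epoxide oxygen) and cleaves the glycol in a Malaprade cleavage, releasing acetone and leaving the acetate and the 2,3-alkene untouched.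

Step 3
Reactants: 4 3-bromofuran; 3 (E)-3-methyl-6-oxohex-2-en-1-yl acetate
Product: 7 (E)-6-(furan-3-yl)-6-hydroxy-3-methylhex-2-en-1-yl acetate (racemic carbinol), via 3-furyllithium 5 (not isolated), via 3-furylmagnesium bromide 6 (not isolated)
Conditions: n-BuLi, THF, −78 °C; MgBr2·OEt2, −78 °C; then 3, −78 → −40 °C; H2O/NH4Cl
Reagents that add atoms: none
Why: Bromine–lithium exchange at −78 °C gives 3-furyllithium without drift to the 2-lithio isomer, and after transmetalation the Grignard 1,2-addition to the aldehyde should far outpace attack on the acetate; the carbinol centre is racemic and is erased in step 4.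

Step 4
Reactants: 7 (E)-6-(furan-3-yl)-6-hydroxy-3-methylhex-2-en-1-yl acetate
Product: 8 (E)-6-(furan-3-yl)-3-methyl-6-oxohex-2-en-1-yl acetate
Conditions: DMP (1.2 equiv), CH2Cl2, 0 °C → rt
Reagents that add atoms: none
Why: Dess–Martin oxidation of the secondary furyl carbinol to the ketone is mild enough to leave the allylic acetate, the alkene and the furan intact, and it removes the uncontrolled stereocentre.

Step 5
Reactants: 8 (E)-6-(furan-3-yl)-3-methyl-6-oxohex-2-en-1-yl acetate
Product: 9 (E)-5-[2-(furan-3-yl)-1,3-dioxolan-2-yl]-3-methylpent-2-en-1-yl acetate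
Conditions: HOCH2CH2OH (5 equiv), HC(OEt)3 (1.5 equiv), TsOH·H2O (5 mol%), CH2Cl2, rt
Reagents that add atoms: ethylene glycol, OCCO
Why: Acid-catalysed ketalisation, driven at room temperature by the orthoformate as water scavenger, should convert the ketone (the ester being inert) into the dioxolane that must shield C1 from the carbanions of step 11, without ionising the allylic acetate.

Step 6
Reactants: 9 (E)-5-[2-(furan-3-yl)-1,3-dioxolan-2-yl]-3-methylpent-2-en-1-yl acetate
Product: 10 (E)-5-[2-(furan-3-yl)-1,3-dioxolan-2-yl]-3-methylpent-2-en-1-ol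
Conditions: K2CO3 (cat.), MeOH, 0 °C → rt
Reagents that add atoms: none
Why: Base-catalysed transesterification with methanol removes the acetate under conditions to which the acid-labile dioxolane, the furan and the E-alkene are inert.

Step 7
Reactants: 10 (E)-5-[2-(furan-3-yl)-1,3-dioxolan-2-yl]-3-methylpent-2-en-1-ol
Product: 12 2-[(E)-5-bromo-3-methylpent-3-en-1-yl]-2-(furan-3-yl)-1,3-dioxolane, via allylic mesylate 11 (not isolated)
Conditions: MsCl, Et3N, THF, −40 °C; then LiBr (4 equiv), THF, −40 → 0 °C
Reagents that add atoms: lithium bromide, [Li+].[Br-]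
Why: Mesylation followed by in situ SN2 displacement with bromide converts the primary allylic alcohol into the bromide without acid, direct displacement at the primary carbon preserving the E geometry and sparing the dioxolane.

Step 8
Reactants: 13 (R)-3-bromo-2-methylpropan-1-ol
Product: 14 (R)-(3-bromo-2-methylpropoxy)(tert-butyl)dimethylsilane
Conditions: TBSCl, imidazole, CH2Cl2, 0 °C → rt
Reagents that add atoms: tert-butyldimethylsilyl chloride, CC(C)(C)[Si](C)(C)Cl
Why: Silylation of the primary alcohol (silyl ether formation) is routine and touches neither the stereocentre nor the primary bromide.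

Step 9
Reactants: 14 (R)-(3-bromo-2-methylpropoxy)(tert-butyl)dimethylsilane
Product: 16 (S)-4-[(tert-butyldimethylsilyl)oxy]-3-methylbutan-1-ol, via Grignard reagent 15 (not isolated)
Conditions: Mg (I2-activated), THF, 45 °C; then CH2O (gas, from cracked (CH2O)n), 0 °C → rt; H2O/NH4Cl
Reagents that add atoms: formaldehyde, C=O
Why: Grignard formation at the primary bromide and addition to formaldehyde adds the one carbon that becomes C10 without involving the stereocentre, whose descriptor changes from R to S only because the ranking of its substituents changes.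

Step 10
Reactants: 16 (S)-4-[(tert-butyldimethylsilyl)oxy]-3-methylbutan-1-ol
Product: 17 (S)-tert-butyl(4-iodo-2-methylbutoxy)dimethylsilane
Conditions: PPh3, I2, imidazole, CH2Cl2, 0 °C → rt
Reagents that add atoms: iodine, II
Why: Appel-type (Garegg–Samuelsson) iodination converts the unhindered primary alcohol into the iodide by SN2 displacement of the alkoxyphosphonium, imidazole keeping the medium non-acidic for the silyl ether.

Step 11
Reactants: 18 isobutene; 17 (S)-tert-butyl(4-iodo-2-methylbutoxy)dimethylsilane; 12 2-[(E)-5-bromo-3-methylpent-3-en-1-yl]-2-(furan-3-yl)-1,3-dioxolane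
Product: 21 tert-butyl{[(2S,9E)-12-[2-(furan-3-yl)-1,3-dioxolan-2-yl]-2,10-dimethyl-6-methylidenedodec-9-en-1-yl]oxy}dimethylsilane, via dipotassium isobutene dianion 19 (not isolated), via monoalkylated allylpotassium 20 (not isolated)
Conditions: n-BuLi (2.0 equiv), t-BuOK (2.0 equiv), hexane, 0 °C → rt; THF, −78 °C, 17 (0.9 equiv, slow addition), → −50 °C; 12 (1.1 equiv), −78 → −20 °C; aq. NH4Cl
Reagents that add atoms: none
Why: The butyllithium/potassium tert-butoxide superbase removes one allylic proton from each methyl group of isobutene to give the cross-conjugated dianion 19, whose SN2 attack on primary iodide 17 leaves the 2-alkylallyl anion 20, and this then displaces bromide from the primary carbon of 12, so that C9–C10 and C6–C7 are made in one flask. The closest known reaction type is the alkylation of dimetalated isobutene (trimethylenemethane dianion) with alkyl halides, the second stage being a Wurtz-type allyl–allyl coupling. No ring is closed and no stereocentre is created; C12 is remote from the reacting carbon of 17 and the E-alkene of 12 is kept because displacement occurs at its sp3 carbon. Mono- before cross-alkylation is needed and should be secured by the higher nucleophilicity of the dianion over the monoanion, by slow addition of slightly less than one equivalent of 17 at −78 °C and by adding 12 only afterwards. Because the two ends of anion 20 are identical CH2 groups, bonding through either yields the same exo-methylene product, and direct displacement at CH2Br of 12 is preferred over allylic transposition since the far alkene carbon C4 carries two carbon substituents. The ketone is masked as the dioxolane and the alcohol as a silyl ether, and halogen–metal exchange with 17 is disfavoured because it would trade a delocalised allyl anion for a primary alkyl anion.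

Step 12
Reactants: 21 silyl ether from step 11
Product: 22 (2S,9E)-12-[2-(furan-3-yl)-1,3-dioxolan-2-yl]-2,10-dimethyl-6-methylidenedodec-9-en-1-ol
Conditions: Bu4NF (1.2 equiv), THF, 0 °C → rt
Reagents that add atoms: none
Why: Fluoride-induced desilylation is driven by Si–F bond formation and is orthogonal to the dioxolane, the furan and the alkenes.

Step 13
Reactants: 22 (2S,9E)-12-[2-(furan-3-yl)-1,3-dioxolan-2-yl]-2,10-dimethyl-6-methylidenedodec-9-en-1-ol
Product: 23 (2S,9E)-12-[2-(furan-3-yl)-1,3-dioxolan-2-yl]-2,10-dimethyl-6-methylidenedodec-9-enal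
Conditions: DMP (1.3 equiv), pyridine (3 equiv), CH2Cl2, 0 °C; used at once
Reagents that add atoms: none
Why: Pyridine-buffered Dess–Martin oxidation should give the α-branched aldehyde without acid (dioxolane retained) and without the basic exposure that would epimerise C12.

Step 14
Reactants: 24 ethyl 2-(diphenoxyphosphoryl)acetate
Product: 25 ethyl 2-diazo-2-(diphenoxyphosphoryl)acetate
Conditions: p-ABSA (1.2 equiv), DBU (1.3 equiv), MeCN, 0 °C → rt
Reagents that add atoms: 4-acetamidobenzenesulfonyl azide, CC(=O)Nc1ccc(cc1)S(=O)(=O)N=[N+]=[N-]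
Why: Regitz diazo transfer to the doubly activated methylene of a phosphonoacetate is standard.

Step 15
Reactants: 25 ethyl 2-diazo-2-(diphenoxyphosphoryl)acetate
Product: 26 ethyl 2-(diphenoxyphosphoryl)-2-(propanoyloxy)acetate (racemic)
Conditions: EtCO2H (3 equiv), Rh2(OAc)4 (1 mol%), benzene, 80 °C
Reagents that add atoms: propanoic acid, CCC(=O)O
Why: Rhodium-carbenoid O–H insertion into the carboxylic acid installs the α-acyloxy group under neutral conditions that spare the aryl phosphonate esters; the new centre is racemic and becomes sp2 in step 16.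

Step 16
Reactants: 26 ethyl 2-(diphenoxyphosphoryl)-2-(propanoyloxy)acetate; 23 aldehyde from step 13
Product: 28 ethyl (2E,4S,11E)-14-[2-(furan-3-yl)-1,3-dioxolan-2-yl]-4,12-dimethyl-8-methylidene-2-(propanoyloxy)tetradeca-2,11-dienoate, via sodium phosphonate 27 (not isolated)
Conditions: 26 (1.3 equiv), NaH (1.2 equiv), THF, 0 °C; then 23, −78 → −20 °C
Reagents that add atoms: none
Why: Horner–Wadsworth–Emmons olefination in its diaryl phosphonate (Ando-type) form, in which fast irreversible collapse of the kinetically preferred adduct should place the chain cis to the ester group (trans to the acyloxy oxygen, 2E), while addition of the aldehyde to the preformed weakly basic anion at −78 °C should protect C12.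

Step 17
Reactants: 28 enol ester from step 16
Product: 30 (5E)-5-[(2S,9E)-13-(furan-3-yl)-2,10-dimethyl-6-methylidene-13-oxotridec-9-en-1-ylidene]-4-hydroxy-3-methylfuran-2(5H)-one (CNP0018618.1), via lithium tetronate ketal 29 (not isolated)
Conditions: LiN(SiMe3)2 (2.5 equiv), THF, −78 → −20 °C; then 0.5 M HCl to pH 2, THF–H2O, 0 °C → rt
Reagents that add atoms: water, O
Why: Dieckmann condensation, in which the propanoate enolate attacks the cis-disposed ethyl ester in a 5-exo-trig closure made irreversible by tetronate salt formation and carries the alkene geometry (chain cis to C4) over unchanged, after which brief dilute acid hydrolyses the furan-stabilised dioxolane to the ketone.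

Compound list
1 | geranyl acetate | CC(C)=CCC/C(C)=C/COC(C)=O | starting material
2 | (E)-5-(3,3-dimethyloxiran-2-yl)-3-methylpent-2-en-1-yl acetate (racemic) | CC1(C)OC1CC/C(C)=C/COC(C)=O | intermediate
3 | (E)-3-methyl-6-oxohex-2-en-1-yl acetate | O=CCC/C(C)=C/COC(C)=O | intermediate
4 | 3-bromofuran | Brc1ccoc1 | starting material
5 | 3-furyllithium | [Li]c1ccoc1 | intermediate
6 | 3-furylmagnesium bromide | Br[Mg]c1ccoc1 | intermediate
7 | (E)-6-(furan-3-yl)-6-hydroxy-3-methylhex-2-en-1-yl acetate (racemic) | CC(=O)OC/C=C(\C)CCC(O)c1ccoc1 | intermediate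
8 | (E)-6-(furan-3-yl)-3-methyl-6-oxohex-2-en-1-yl acetate | CC(=O)OC/C=C(\C)CCC(=O)c1ccoc1 | intermediate
9 | (E)-5-[2-(furan-3-yl)-1,3-dioxolan-2-yl]-3-methylpent-2-en-1-yl acetate | CC(=O)OC/C=C(\C)CCC1(c2ccoc2)OCCO1 | intermediate
10 | (E)-5-[2-(furan-3-yl)-1,3-dioxolan-2-yl]-3-methylpent-2-en-1-ol | OC/C=C(\C)CCC1(c2ccoc2)OCCO1 | intermediate
11 | (E)-5-[2-(furan-3-yl)-1,3-dioxolan-2-yl]-3-methylpent-2-en-1-yl methanesulfonate | CS(=O)(=O)OC/C=C(\C)CCC1(c2ccoc2)OCCO1 | intermediate
12 | 2-[(E)-5-bromo-3-methylpent-3-en-1-yl]-2-(furan-3-yl)-1,3-dioxolane | BrC/C=C(\C)CCC1(c2ccoc2)OCCO1 | intermediate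
13 | (R)-3-bromo-2-methylpropan-1-ol | BrC[C@H](C)CO | starting material
14 | (R)-(3-bromo-2-methylpropoxy)(tert-butyl)dimethylsilane | BrC[C@H](C)CO[Si](C)(C)C(C)(C)C | intermediate
15 | [(R)-3-(tert-butyldimethylsilyloxy)-2-methylpropyl]magnesium bromide | Br[Mg]C[C@H](C)CO[Si](C)(C)C(C)(C)C | intermediate
16 | (S)-4-[(tert-butyldimethylsilyl)oxy]-3-methylbutan-1-ol | OCC[C@H](C)CO[Si](C)(C)C(C)(C)C | intermediate
17 | (S)-tert-butyl(4-iodo-2-methylbutoxy)dimethylsilane | ICC[C@H](C)CO[Si](C)(C)C(C)(C)C | intermediate
18 | isobutene | C=C(C)C | starting material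
19 | 2-methylidenepropane-1,3-diyldipotassium (isobutene dianion) | [K]CC(=C)C[K] | intermediate
20 | {(S)-6-[(tert-butyldimethylsilyl)oxy]-5-methyl-2-methylidenehexyl}potassium | [K]CC(=C)CCC[C@H](C)CO[Si](C)(C)C(C)(C)C | intermediate
21 | tert-butyl{[(2S,9E)-12-[2-(furan-3-yl)-1,3-dioxolan-2-yl]-2,10-dimethyl-6-methylidenedodec-9-en-1-yl]oxy}dimethylsilane | C=C(CC/C=C(\C)CCC1(c2ccoc2)OCCO1)CCC[C@H](C)CO[Si](C)(C)C(C)(C)C | intermediate
22 | (2S,9E)-12-[2-(furan-3-yl)-1,3-dioxolan-2-yl]-2,10-dimethyl-6-methylidenedodec-9-en-1-ol | C=C(CC/C=C(\C)CCC1(c2ccoc2)OCCO1)CCC[C@H](C)CO | intermediate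
23 | (2S,9E)-12-[2-(furan-3-yl)-1,3-dioxolan-2-yl]-2,10-dimethyl-6-methylidenedodec-9-enal | C=C(CC/C=C(\C)CCC1(c2ccoc2)OCCO1)CCC[C@H](C)C=O | intermediate
24 | ethyl 2-(diphenoxyphosphoryl)acetate | CCOC(=O)CP(=O)(Oc1ccccc1)Oc1ccccc1 | starting material
25 | ethyl 2-diazo-2-(diphenoxyphosphoryl)acetate | CCOC(=O)C(=[N+]=[N-])P(=O)(Oc1ccccc1)Oc1ccccc1 | intermediate
26 | ethyl 2-(diphenoxyphosphoryl)-2-(propanoyloxy)acetate (racemic) | CCOC(=O)C(OC(=O)CC)P(=O)(Oc1ccccc1)Oc1ccccc1 | intermediate
27 | sodium salt of 26 (phosphonate carbanion) | [Na+].CCOC(=O)[C-](OC(=O)CC)P(=O)(Oc1ccccc1)Oc1ccccc1 | intermediate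
28 | ethyl (2E,4S,11E)-14-[2-(furan-3-yl)-1,3-dioxolan-2-yl]-4,12-dimethyl-8-methylidene-2-(propanoyloxy)tetradeca-2,11-dienoate | C=C(CC/C=C(\C)CCC1(c2ccoc2)OCCO1)CCC[C@H](C)/C=C(/OC(=O)CC)C(=O)OCC | intermediate
29 | lithium salt of (5E)-5-[(2S,9E)-12-[2-(furan-3-yl)-1,3-dioxolan-2-yl]-2,10-dimethyl-6-methylidenedodec-9-en-1-ylidene]-4-hydroxy-3-methylfuran-2(5H)-one | C=C(CC/C=C(\C)CCC1(c2ccoc2)OCCO1)CCC[C@H](C)/C=C1/OC(=O)C(C)=C1[O-].[Li+] | intermediate
30 | (5E)-5-[(2S,9E)-13-(furan-3-yl)-2,10-dimethyl-6-methylidene-13-oxotridec-9-en-1-ylidene]-4-hydroxy-3-methylfuran-2(5H)-one | C=C(CC/C=C(\C)CCC(=O)c1ccoc1)CCC[C@H](C)/C=C1/OC(=O)C(C)=C1O | target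

Total step count: 17. Longest linear sequence: 12 steps (steps 1–7, 11–13, 16 and 17, from geranyl acetate).

Steps most likely to fail

Step 11. The sequence may go astray by double alkylation of the dianion with one electrophile, by proton transfer to the allyl anion (from the furan C2–H or the medium) before the second alkylation, or by attack with allylic transposition. The fallback sets out from 17 and 12 and returns at 21; it reverses the polarity at C6/C7 and uses a sulfone-stabilised carbanion. Iodide 17 is converted (Mg, THF) into [(S)-4-(tert-butyldimethylsilyloxy)-3-methylbutyl]magnesium iodide F1, which is coupled under Li2CuCl4 catalysis with an excess of commercial 3-chloro-2-(chloromethyl)prop-1-ene to give tert-butyl{[(S)-6-(chloromethyl)-2-methylhept-6-en-1-yl]oxy}dimethylsilane F2 (C9–C10 bond). Bromide 12 is treated with PhSO2Na in DMF to give 2-(furan-3-yl)-2-[(E)-3-methyl-5-(phenylsulfonyl)pent-3-en-1-yl]-1,3-dioxolane F3. Its α-sulfonyl carbanion (n-BuLi, THF, −78 °C) is alkylated by F2 in a Biellmann-type coupling (C6–C7 bond) to give the C6-phenylsulfonyl coupled product F4 as a mixture at C6. Reductive desulfonylation (LiBHEt3, PdCl2(dppp) cat., THF, 0 °C), with hydride delivered to the less substituted allyl terminus, should give 21.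

Step 16. The olefination may lose its geometric preference, so that the chain ends trans to the ester, or the aldehyde may epimerise at C12 by enolisation. The fallback sets out from 23 and returns at 29; it forms the ring before the alkene and sorts the geometry by separation. 4-Methoxy-3-methylfuran-2(5H)-one F5, prepared from commercial 3-methyltetronic acid (Me2SO4, K2CO3, acetone), is deprotonated at C5 with LiN(i-Pr)2 (THF, −78 °C) and added to 23 to give the vinylogous aldol adducts F6. Mesylation (MsCl, Et3N) to the secondary mesylate F7 and elimination with DBU should give the 5-ylidene methyl tetronate as both geometric isomers. The isomer with the chain cis to C4, the (E)-ylidene methyl tetronate F8, is taken by chromatography, and the other isomer is re-equilibrated by irradiation at 350 nm and recycled. O-Demethylation with n-PrSLi in DMF gives lithium tetronate 29, which enters the acid stage of step 17.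

Step 17. The exocyclic alkene may isomerise to its more stable geometry while the free tetronic acid sits in aqueous acid, and the liberated acid may make the hydrolysis hard to stop cleanly. The fallback sets out from 28 and returns at 30; it moves the ketone release ahead of ring closure. The dioxolane is removed while the molecule is still a neutral enol ester (PPTS, acetone–H2O, rt) to give the keto enol ester ethyl (2E,4S,11E)-14-(furan-3-yl)-4,12-dimethyl-8-methylidene-14-oxo-2-(propanoyloxy)tetradeca-2,11-dienoate F9. Dieckmann closure with LiN(SiMe3)2 (3.5 equiv, the ketone resting as its enolate; THF, −78 → −20 °C) and a quench into cold aqueous citric acid (pH 3) with immediate extraction should give 30.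

Further compounds
F1 | step 11 | [(S)-4-(tert-butyldimethylsilyloxy)-3-methylbutyl]magnesium iodide | I[Mg]CC[C@H](C)CO[Si](C)(C)C(C)(C)C
F2 | step 11 | tert-butyl{[(S)-6-(chloromethyl)-2-methylhept-6-en-1-yl]oxy}dimethylsilane | ClCC(=C)CCC[C@H](C)CO[Si](C)(C)C(C)(C)C
F3 | step 11 | 2-(furan-3-yl)-2-[(E)-3-methyl-5-(phenylsulfonyl)pent-3-en-1-yl]-1,3-dioxolane | O=S(=O)(C/C=C(\C)CCC1(c2ccoc2)OCCO1)c1ccccc1
F4 | step 11 | C6-phenylsulfonyl derivative of 21 (mixture at C6) | C=C(CC(/C=C(\C)CCC1(c2ccoc2)OCCO1)S(=O)(=O)c1ccccc1)CCC[C@H](C)CO[Si](C)(C)C(C)(C)C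
F5 | step 16 | 4-methoxy-3-methylfuran-2(5H)-one | COC1=C(C)C(=O)OC1
F6 | step 16 | aldol adducts of F5 and 23 (mixture at the two new centres) | C=C(CC/C=C(\C)CCC1(c2ccoc2)OCCO1)CCC[C@H](C)C(O)C1OC(=O)C(C)=C1OC
F7 | step 16 | methanesulfonate of F6 | C=C(CC/C=C(\C)CCC1(c2ccoc2)OCCO1)CCC[C@H](C)C(OS(C)(=O)=O)C1OC(=O)C(C)=C1OC
F8 | step 16 | (5E)-5-[(2S,9E)-12-[2-(furan-3-yl)-1,3-dioxolan-2-yl]-2,10-dimethyl-6-methylidenedodec-9-en-1-ylidene]-4-methoxy-3-methylfuran-2(5H)-one | C=C(CC/C=C(\C)CCC1(c2ccoc2)OCCO1)CCC[C@H](C)/C=C1/OC(=O)C(C)=C1OC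
F9 | step 17 | ethyl (2E,4S,11E)-14-(furan-3-yl)-4,12-dimethyl-8-methylidene-14-oxo-2-(propanoyloxy)tetradeca-2,11-dienoate | C=C(CC/C=C(\C)CCC(=O)c1ccoc1)CCC[C@H](C)/C=C(/OC(=O)CC)C(=O)OCC
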